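**Assumption (one line):** enantiopure (R)-β-butyrolactone is commercially available, and the Pauson–Khand closure sets C1 anti to the C10 methyl, as the target requires (1R,7S,8R,10S).

## Retrosynthetic overview
1. Torilin comes from the 8,11-diol enone 16 by angeloylation of the secondary C8-OH and then acetylation of the tertiary C11-OH.
2. The 5-7 bicyclic enone 16 comes from an intramolecular Pauson–Khand reaction of the 1,8-enyne 15. This step closes the seven-membered ring and builds the methyl-cyclopentenone at the same time, with C1 set by C10.
3. Enyne 15 comes from ester 14 by double MeMgBr addition. Ester 14 comes from an Evans syn aldol between the alkynoyl imide 12 and the chiral aldehyde 4. This is the convergent C7–C8 coupling that sets C7 and C8.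
4. Aldehyde 4 comes from (R)-β-butyrolactone by cuprate opening, reduction and oxidation. Imide 12 comes from hex-4-ynoic acid and a valine-derived oxazolidinone.

## Forward route

**Step 1**
Reactants: 1, (R)-β-butyrolactone
Product: 2, (S)-3-methylpent-4-enoic acid
Conditions: (CH2=CH)2CuMgBr (from vinylMgBr, CuI 2:1), THF, –40 → 0 °C; then H3O+
Reagents that add atoms: vinylmagnesium bromide, C=C[Mg]Br
Why: Cuprates attack β-lactones at C4 by SN2, so the C4 centre is inverted ((R)-lactone gives (S)-acid) and C10 is set. This is cuprate ring-opening of a β-lactone.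

**Step 2**
Reactants: 2
Product: 3, (S)-3-methylpent-4-en-1-ol
Conditions: LiAlH4, THF, 0 °C → rt
Reagents that add atoms: none
Why: The carboxylic acid is reduced to the primary alcohol, and the remote stereocentre is untouched. This is a hydride reduction.

**Step 3**
Reactants: 3
Product: 4, (S)-3-methylpent-4-enal
Conditions: Dess–Martin periodinane, NaHCO3, CH2Cl2, 0 °C → rt
Reagents that add atoms: none
Why: Mild oxidation gives the aldehyde with no epimerisation, because the stereocentre is β to the carbonyl. This is a Dess–Martin oxidation.

**Step 4**
Reactants: 5, tert-butyl acetate; 6, 1-bromobut-2-yne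
Product: 7, tert-butyl hex-4-ynoate
Conditions: LDA, THF, –78 → 0 °C
Reagents that add atoms: none (LDA leaves no atoms)
Why: The ester enolate is alkylated SN2 at the propargylic bromide, putting C6, C5, C4 and C15 in place. This is enolate alkylation.

**Step 5**
Reactants: 7
Product: 8, hex-4-ynoic acid
Conditions: TFA, CH2Cl2, rt
Reagents that add atoms: none
Why: Acid-mediated loss of isobutene cleaves the tert-butyl ester, and the alkyne survives. This is tert-butyl ester cleavage.

**Step 6**
Reactants: 9, L-valine
Product: 10, (S)-valinol
Conditions: LiAlH4, THF, reflux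
Reagents that add atoms: none
Why: The amino acid is reduced to the amino alcohol with retention of configuration. This is a hydride reduction.

**Step 7**
Reactants: 10
Product: 11, (S)-4-isopropyloxazolidin-2-one
Conditions: (EtO)2C=O, K2CO3, 135 °C, EtOH distilled off
Reagents that add atoms: diethyl carbonate, CCOC(=O)OCC (supplies the ring C=O)
Why: Carbonate exchange followed by cyclisation closes the cyclic carbamate, and the stereocentre is unchanged. This is oxazolidinone formation from an amino alcohol.

**Step 8**
Reactants: 8, hex-4-ynoic acid; 11
Product: 12, (S)-3-(hex-4-ynoyl)-4-isopropyloxazolidin-2-one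
Conditions: PivCl, Et3N, THF, –20 → 0 °C; then 11, LiCl, rt
Reagents that add atoms: none (PivCl leaves no atoms in the product)
Why: The mixed pivalic anhydride acylates the oxazolidinone nitrogen regioselectively to give the Evans imide. This is mixed-anhydride N-acylation.

**Step 9 (convergent coupling)**
Reactants: 12; 4
Product: 13, syn-aldol imide
Conditions: Bu2BOTf, Et3N, CH2Cl2, –78 → 0 °C; then 4 at –78 → 0 °C; then H2O2, MeOH/pH 7 buffer
Reagents that add atoms: none (boron is removed in the workup)
Why: The Z(O)-boron enolate adds through a Zimmerman–Traxler chair, and the (S)-auxiliary directs the aldehyde to the face opposite the isopropyl group. This gives the (2S,3R) syn adduct, which sets C7 (S) and C8 (R), and the auxiliary overrides the weak β-stereocentre of 4. This is an Evans syn aldol.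

**Step 10**
Reactants: 13
Product: 14, methyl β-hydroxy ester (auxiliary 11 is recovered)
Conditions: NaOMe, MeOH, 0 °C
Reagents that add atoms: methanol, CO (the OMe group is retained)
Why: Methoxide attacks the exocyclic imide carbonyl selectively and no stereocentre is touched at 0 °C. This is Evans auxiliary methanolysis.

**Step 11**
Reactants: 14
Product: 15, enyne diol
Conditions: MeMgBr (5 equiv), THF, 0 °C → rt
Reagents that add atoms: methylmagnesium bromide, C[Mg]Br (supplies C12 and C13)
Why: The alkoxide forms first, then two methyl additions convert the ester into the dimethyl carbinol (C11), and the alkene and alkyne are inert. This is double Grignard addition to an ester.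

**Step 12**
Reactants: 15
Product: 16, (1R,7S,8R,10S)-8,11-dihydroxyguai-4-en-3-one
Conditions: Co2(CO)8, CH2Cl2, rt; then n-BuSMe, toluene, CO (1 atm), 80 °C
Reagents that add atoms: carbon monoxide, [C-]#[O+] (becomes C3)
Why: The alkyne–Co2(CO)6 complex inserts the vinyl group to form the C1–C5 bond, closing the seven-membered ring. CO insertion then gives the 4-methylcyclopentenone. C1 is set by the allylic C10 methyl, which directs C–C bond formation anti to itself; C7 and C8 are untouched. This is an intramolecular Pauson–Khand reaction.

**Step 13**
Reactants: 16; 17, angelic acid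
Product: 18, 8-O-angeloyl ester
Conditions: 17, 2,4,6-Cl3C6H2COCl, Et3N, THF, rt; then 16, DMAP, toluene, rt
Reagents that add atoms: none (the trichlorobenzoyl group leaves)
Why: The mixed anhydride acylates the less hindered secondary C8-OH and leaves the tertiary C11-OH alone. The mild, non-isomerising conditions keep the (Z)-angelate geometry. This is Yamaguchi esterification.

**Step 14**
Reactants: 18
Product: 19, torilin
Conditions: Ac2O, Sc(OTf)3 (cat.), MeCN, 0 °C
Reagents that add atoms: acetic anhydride, CC(=O)OC(C)=O
Why: Lewis-acid catalysis acetylates the hindered tertiary alcohol at low temperature, and the enone and angelate survive. This is Sc(OTf)3-catalysed acetylation.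

## Compound list
1 | (R)-β-butyrolactone, (R)-4-methyloxetan-2-one | C[C@@H]1CC(=O)O1 | starting material
2 | (S)-3-methylpent-4-enoic acid | C=C[C@@H](C)CC(=O)O | intermediate
3 | (S)-3-methylpent-4-en-1-ol | C=C[C@@H](C)CCO | intermediate
4 | (S)-3-methylpent-4-enal | C=C[C@@H](C)CC=O | intermediate
5 | tert-butyl acetate | CC(=O)OC(C)(C)C | starting material
6 | 1-bromobut-2-yne | CC#CCBr | starting material
7 | tert-butyl hex-4-ynoate | CC#CCCC(=O)OC(C)(C)C | intermediate
8 | hex-4-ynoic acid | CC#CCCC(=O)O | intermediate
9 | L-valine | CC(C)[C@H](N)C(=O)O | starting material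
10 | (S)-valinol | CC(C)[C@H](N)CO | intermediate
11 | (S)-4-isopropyloxazolidin-2-one | CC(C)[C@H]1COC(=O)N1 | intermediate
12 | (S)-3-(hex-4-ynoyl)-4-isopropyloxazolidin-2-one | CC#CCCC(=O)N1[C@@H](C(C)C)COC1=O | intermediate
13 | (S)-3-[(2S,3R,5S)-2-(but-2-yn-1-yl)-3-hydroxy-5-methylhept-6-enoyl]-4-isopropyloxazolidin-2-one | C=C[C@@H](C)C[C@@H](O)[C@H](CC#CC)C(=O)N1[C@@H](C(C)C)COC1=O | intermediate
14 | methyl (2S,3R,5S)-2-(but-2-yn-1-yl)-3-hydroxy-5-methylhept-6-enoate | C=C[C@@H](C)C[C@@H](O)[C@H](CC#CC)C(=O)OC | intermediate
15 | (3S,4R,6S)-3-(but-2-yn-1-yl)-2,6-dimethyloct-7-ene-2,4-diol | C=C[C@@H](C)C[C@@H](O)[C@H](CC#CC)C(C)(C)O | intermediate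
16 | (1R,7S,8R,10S)-8,11-dihydroxyguai-4-en-3-one | O[C@@H]1C[C@H](C)[C@H]2CC(=O)C(C)=C2C[C@@H]1C(C)(C)O | intermediate
17 | angelic acid, (Z)-2-methylbut-2-enoic acid | C/C=C(/C)C(=O)O | starting material
18 | 8-O-angeloyl-8,11-dihydroxyguai-4-en-3-one | C/C=C(/C)C(=O)O[C@@H]1C[C@H](C)[C@H]2CC(=O)C(C)=C2C[C@@H]1C(C)(C)O | intermediate
19 | torilin (8-angeloyloxy-11-acetoxyguai-4-en-3-one) | C/C=C(/C)C(=O)O[C@@H]1C[C@H](C)[C@H]2CC(=O)C(C)=C2C[C@@H]1C(C)(C)OC(C)=O | target

## Totals
- **Total steps:** 14.
- **Longest linear sequence:** 9 steps (1→2→3→9→10→11→12→13→14; the other two branches also give 9). This is 9/14, about 0.64 of the total.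
- **Three steps most likely to fail:**
  1. **Step 12, Pauson–Khand.** Closing a seven-membered ring from a 1,8-enyne can be low-yielding, and C1 diastereoselectivity is not guaranteed.
     - Fallback: use a zirconocene-mediated (Negishi) enyne cyclisation followed by CO insertion instead of the cobalt route.
     - If the wrong C1 epimer forms, epimerise it through the enone dienolate (t-BuOK, t-BuOH) to the thermodynamic isomer.
  2. **Step 9, Evans aldol.** The α-propargylic, hindered imide with a chiral aldehyde may give a poor diastereomer ratio or some retro-aldol.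
     - Fallback: set C8 with an acetate aldol and alkylate the β-hydroxy ester dianion with 1-bromobut-2-yne (Frater–Seebach, giving the 2,3-anti product).
     - Then invert C8 by Mitsunobu (p-nitrobenzoic acid, then methanolysis) to reach the syn relationship.
  3. **Step 14, tertiary acetylation with the angelate present.** Risks are angelate-to-tiglate isomerisation, dehydration of the tertiary alcohol, and a low conversion.
     - Fallback: reorder. Protect C8-OH of 15 as the TBS ether (TBSOTf), acetylate C11-OH, run the Pauson–Khand reaction, remove TBS with HF·pyridine, and install the angelate last.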